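- You asked for a quick number and guessed that the amount of Z counts. The easy step came first: over their last two readings, D held at 42.6 % in the south-east run and 39.2 % in the west run, with E read at 0 % and 0 % at the end, so I read D there as a plateau.

| flask | E | Z | remark | time |
|---|---|---|---|---|
| north-east | 0.075 M | 7.5 mM | run made earlier |  |
| south-east | 0.30 M | 7.5 mM | run made earlier |  |
| west | 0.15 M | 15 mM | run made earlier |  |
| flask | 0.15 M | 7.50 mM |  | 8.0 h |

| run | time / h | E / % | D / % |
|---|---|---|---|
| north-east | 1.00 | 21.3 | 28.9 |
| north-east | 2.00 | 5.2 | 36.8 |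
| north-east | 3.00 | 1.2 | 38.7 |
| north-east | 4.00 | 0 | 39.2 |
| north-east | 5.00 | 0.9 | 39.1 |
| north-east | 6.00 | 0 | 39.9 |
| south-east | 0.417 | 53.4 | 15.0 |
| south-east | 1.33 | 14.2 | 34.8 |
| south-east | 2.50 | 2.5 | 41.2 |
| south-east | 4.00 | 0.3 | 42.4 |
| south-east | 5.00 | 0 | 42.6 |
| south-east | 6.00 | 0 | 42.6 |
| west | 1.33 | 13.6 | 32.1 |
| west | 2.50 | 2.7 | 38.3 |
| west | 4.00 | 0.7 | 39.3 |
| west | 5.00 | 0 | 39.2 |
| west | 6.00 | 0 | 39.2 |

(each reading ± 0.3 percentage points)

- a species is counted by the E in it: one X counts as two
- the analysis behind the earlier runs scatters by 0.3 percentage points, standard deviation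
- reactions considered so far: E -> J; J <-> D; 2 E -> X; E + Z -> G
- the reaction counts as stopped when no species that holds the E changes by six tenths of a point or more over the second half of the time

1. which holds at 8.0 h: what has brought the reaction to rest, or that it has not come to rest (forward and back rates have come level / all of E has reacted / it is still moving)
2. part of the E gone at 8.0 h
3. the D standing at 8.0 h, as a percentage of the E charged

- The north-east and west runs differ in both charges: E 0.075 M against 0.15 M, Z 7.5 mM against 15 mM. Yet their late D readings are 39.4 % on average and 39.2 %. What they share is the ratio of Z to E.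
- For this flask, the Z toll is 5.00 %: the charged Z over the charged E. I took it as the share of E lost one for one to G, with Z as the limiting reagent of that side path.
- I called D over the E left after the toll the D share. It reads 43.7 % in the south-east run and 43.6 % in the west run.
- For this flask, that gives D of 41.5 %. My forecast was 41.5 % of D, 100 % of E gone, and this end: forward and back rates have come level. I wrote that “the rest is set by equilibrium”.
- At 8.0 h the flask gave D of 41.6 % and E gone >99.9 %. Its end was: all of E has reacted. The toll of 5.00 % stood there as G, at 5.00 %.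

    E → J (k = 3.96 × 10⁻⁴ s⁻¹)
    J ⇌ D (K = 0.780, k = 9.72 × 10⁻⁴ s⁻¹)
    2 E → X (k = 2.65 × 10⁻⁶ M⁻¹ s⁻¹)
    E + Z → G (k = 0.0398 M⁻¹ s⁻¹)

- The neighbouring flask held 0.030 M of Z with the same E. Its toll is 20.0 %, so the D share gives D of 35.0 %. At 8.00 h, Z stood at 0 % of its charge and G at 20.0 %. Its D stood at 35.0 %.

(All runs were computed from invented constants, noise included.)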